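**Plan**
- Retrosynthesis: the aryl–O–CH2 ether is cut first (umbelliferone comes in last), then the ring bond between the gem-dimethyl carbon and the ring CH that carries the side chain.
- Enabling feature: in the cyclohexanone the gem-dimethyl carbon is the α-carbon of the ring ketone, and its neighbour CH is bonded to the ring C(CH3)OH. The ring is therefore the product of a ketone enolate opening a cis-trisubstituted epoxide (CH–O–C(CH3)) in the same chain, with release of epoxide strain.
- Further cuts: acyl–isopropenyl bond (Weinreb amide + Grignard), the CH2–CH2 bond beside the olefin (allylic bromide + amide enolate), the Z-olefin (Still–Gennari), back to an aldehyde from (R)-linalool.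
- Forward: the C15 chain is built linearly (7 C from linalool, 3 from the phosphonate, 2 from the acetamide, 3 from the Grignard reagent), the only carbocycle closes in the key step, and the coumarin is attached last.
- Stereochemistry: the chain carbinol comes from (R)-linalool. The ring CH/C(CH3)OH pair comes from a Shi epoxidation of the Z-olefin and is transcribed stereospecifically in the ring closure (inversion at CH, retention at the carbinol carbon).

Key step: step 10

Remark: (R)-(−)-linalool is taken as enantiomerically pure; its tertiary carbinol carbon becomes the chain carbinol of the target and is never a reacting centre.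

**Step 1**
Reactants: 1 (R)-(−)-linalool
Product: 3 (3R)-3,7-dimethyloct-6-ene-1,3-diol, via B-alkyl-9-borabicyclononane 2 (not isolated)
Conditions: 9-BBN (1.5 equiv), THF, 0 °C → rt; then NaOH, H2O2, 0 °C → rt
Reagents that add atoms: hydrogen peroxide, OO
Why: Hydroboration–oxidation; the bulky dialkylborane should add anti-Markovnikov to the monosubstituted vinyl group only and leave the trisubstituted olefin and the carbinol centre untouched.

**Step 2**
Reactants: 3 (3R)-3,7-dimethyloct-6-ene-1,3-diol
Product: 4 (4R)-2,2,4-trimethyl-4-(4-methylpent-3-en-1-yl)-1,3-dioxane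
Conditions: 2,2-dimethoxypropane, pyridinium p-toluenesulfonate (cat.), CH2Cl2, rt
Reagents that add atoms: 2,2-dimethoxypropane, COC(C)(C)OC
Why: Acetonide formation (transketalisation) ties the primary and the tertiary hydroxyl into one 1,3-dioxane, which later keeps the tertiary alkoxide away from the epoxide.

**Step 3**
Reactants: 4 (4R)-2,2,4-trimethyl-4-(4-methylpent-3-en-1-yl)-1,3-dioxane
Product: 6 3-[(4R)-2,2,4-trimethyl-1,3-dioxan-4-yl]propanal, via secondary ozonide 5 (not isolated)
Conditions: O3, CH2Cl2, −78 °C; then PPh3, −78 °C → rt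
Reagents that add atoms: ozone, [O-][O+]=O
Why: Ozonolysis with reductive work-up cleaves the only olefin to the aldehyde under acid-free conditions, so the acetonide should survive.

**Step 4**
Reactants: 6 3-[(4R)-2,2,4-trimethyl-1,3-dioxan-4-yl]propanal; 7 ethyl 2-[bis(2,2,2-trifluoroethoxy)phosphoryl]propanoate
Product: 9 ethyl (2Z)-2-methyl-5-[(4R)-2,2,4-trimethyl-1,3-dioxan-4-yl]pent-2-enoate, via potassium phosphonate carbanion 8 (not isolated)
Conditions: 7, KN(SiMe3)2, 18-crown-6, THF, −78 °C; then 6, −78 °C
Reagents that add atoms: none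
Why: Still–Gennari olefination; the electron-poor bis(trifluoroethyl) phosphonate with a dissociated potassium counter-ion eliminates under kinetic control and should give the Z-trisubstituted enoate (ester cis to the chain).

**Step 5**
Reactants: 9 ethyl (2Z)-2-methyl-5-[(4R)-2,2,4-trimethyl-1,3-dioxan-4-yl]pent-2-enoate
Product: 10 (2Z)-2-methyl-5-[(4R)-2,2,4-trimethyl-1,3-dioxan-4-yl]pent-2-en-1-ol
Conditions: i-Bu2AlH (2.2 equiv), CH2Cl2, −78 °C; aqueous potassium sodium tartrate
Reagents that add atoms: none
Why: 1,2-Reduction of the enoate by the aluminium hydride gives the allylic alcohol with the olefin geometry unchanged.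

**Step 6**
Reactants: 10 (2Z)-2-methyl-5-[(4R)-2,2,4-trimethyl-1,3-dioxan-4-yl]pent-2-en-1-ol
Product: 11 (4R)-4-[(3Z)-5-bromo-4-methylpent-3-en-1-yl]-2,2,4-trimethyl-1,3-dioxane
Conditions: CBr4, PPh3, 2,6-lutidine (0.2 equiv), CH2Cl2, 0 °C
Reagents that add atoms: carbon tetrabromide, BrC(Br)(Br)Br
Why: Appel bromination converts the primary allylic alcohol by SN2 displacement under near-neutral conditions, which should preserve the Z-olefin and the acetonide.

**Step 7**
Reactants: 11 (4R)-4-[(3Z)-5-bromo-4-methylpent-3-en-1-yl]-2,2,4-trimethyl-1,3-dioxane; 12 N-methoxy-N-methylacetamide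
Product: 14 (4Z)-N-methoxy-N,4-dimethyl-7-[(4R)-2,2,4-trimethyl-1,3-dioxan-4-yl]hept-4-enamide, via lithium amide enolate 13 (not isolated)
Conditions: 12, LiN(i-Pr)2, THF, −78 °C; then 11, DMPU, −78 → −30 °C
Reagents that add atoms: none
Why: Enolate alkylation; SN2 displacement of the primary allylic bromide by the lithium enolate of the Weinreb acetamide adds the two-carbon acyl unit without touching the olefin geometry.

**Step 8**
Reactants: 14 (4Z)-N-methoxy-N,4-dimethyl-7-[(4R)-2,2,4-trimethyl-1,3-dioxan-4-yl]hept-4-enamide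
Product: 15 N-methoxy-N-methyl-3-[(2S,3R)-2-methyl-3-{2-[(4R)-2,2,4-trimethyl-1,3-dioxan-4-yl]ethyl}oxiran-2-yl]propanamide
Conditions: D-fructose-derived Shi ketone (30 mol %), KHSO5 (as Oxone), K2CO3, Bu4NHSO4, MeCN/dimethoxymethane/aqueous Na2B4O7 buffer (pH about 10.5), 0 °C
Reagents that add atoms: potassium peroxymonosulfate, [K+].OOS(=O)(=O)[O-]
Why: Shi asymmetric epoxidation; the chiral dioxirane should attack the trisubstituted olefin through the spiro transition state on the face that makes the CH carbon R, as for other trisubstituted olefins, and the Z geometry is transcribed stereospecifically into the cis-epoxide (2S,3R).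

**Step 9**
Reactants: 15 N-methoxy-N-methyl-3-[(2S,3R)-2-methyl-3-{2-[(4R)-2,2,4-trimethyl-1,3-dioxan-4-yl]ethyl}oxiran-2-yl]propanamide; 16 isopropenylmagnesium bromide
Product: 18 2-methyl-5-[(2S,3R)-2-methyl-3-{2-[(4R)-2,2,4-trimethyl-1,3-dioxan-4-yl]ethyl}oxiran-2-yl]pent-1-en-3-one, via magnesium hemiaminal chelate 17 (not isolated)
Conditions: CH2=C(CH3)MgBr (1.5 equiv), THF, −78 → 0 °C; cold aqueous NH4Cl
Reagents that add atoms: none
Why: Weinreb ketone synthesis; the N-methoxy magnesium chelate holds the tetrahedral adduct until work-up so that the enone forms without over-addition, and the trisubstituted epoxide should be inert to the Grignard reagent at low temperature.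

**Step 10**
Reactants: 18 2-methyl-5-[(2S,3R)-2-methyl-3-{2-[(4R)-2,2,4-trimethyl-1,3-dioxan-4-yl]ethyl}oxiran-2-yl]pent-1-en-3-one
Product: 20 (3R,4S)-4-hydroxy-2,2,4-trimethyl-3-{2-[(4R)-2,2,4-trimethyl-1,3-dioxan-4-yl]ethyl}cyclohexan-1-one, via lithium enolate 19 (not isolated)
Conditions: LiBH(s-Bu)3 (L-Selectride, 1.05 equiv), THF, −78 °C; then −78 °C → rt; aqueous NH4Cl
Reagents that add atoms: none
Why: Proposed new method: the bulky borohydride should deliver hydride to the unsubstituted olefin terminus of the isopropenyl ketone and so generate regiospecifically, with no proton source present, the fully substituted lithium enolate 19, whose α-carbon then opens the lithium-coordinated oxirane by backside attack at its secondary carbon. The closest known reaction types are the trialkylborohydride conjugate reduction–alkylation of enones and the intramolecular opening of epoxides by stabilised carbanions (epoxynitrile cyclisation) or by lithium ketone enolates; their combination on a trisubstituted epoxide with a tetrasubstituted enolate has not been shown. The cyclohexanone closes in a 6-(enolendo) mode that is endo with respect to the oxirane (both oxirane carbons become ring members), whereas the competing 5-exo attack would have to occur at the fully substituted oxirane carbon and join two quaternary centres. The ring CH (C3 of 20) is set by SN2 inversion at the oxirane CH carbon and the carbinol carbon C4 keeps the configuration of the quaternary oxirane carbon, so the cis-epoxide is transcribed into the cis relation of side chain and hydroxyl. The step needs 1,4- over 1,2-hydride delivery, which the unhindered β-methylene and the hindered reagent should secure, and C- over O-alkylation, which the lithium counter-ion and the stereoelectronically allowed six-membered enolendo geometry should favour. Release of epoxide strain and formation of a lithium alkoxide drive the creation of the quaternary carbon.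

**Step 11**
Reactants: 20 (3R,4S)-4-hydroxy-2,2,4-trimethyl-3-{2-[(4R)-2,2,4-trimethyl-1,3-dioxan-4-yl]ethyl}cyclohexan-1-one
Product: 21 (3R,4S)-3-[(3R)-3,5-dihydroxy-3-methylpentyl]-4-hydroxy-2,2,4-trimethylcyclohexan-1-one
Conditions: AcOH/H2O/THF (3:1:1), rt
Reagents that add atoms: none
Why: Acid-catalysed acetal hydrolysis frees the primary and the tertiary chain hydroxyl; the ring carbinol is γ to the ketone and no stereocentre is enolisable, so mild aqueous acid should cause neither retro-aldol cleavage nor epimerisation.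

**Step 12**
Reactants: 21 (3R,4S)-3-[(3R)-3,5-dihydroxy-3-methylpentyl]-4-hydroxy-2,2,4-trimethylcyclohexan-1-one; 22 umbelliferone
Product: 23 7-({(3R)-3-hydroxy-5-[(1R,6S)-6-hydroxy-2,2,6-trimethyl-3-oxocyclohexyl]-3-methylpentyl}oxy)-2H-chromen-2-one
Conditions: PPh3, diisopropyl azodicarboxylate, THF, 0 °C → rt
Reagents that add atoms: none
Why: Mitsunobu etherification; only the primary alcohol can be activated as the alkoxyphosphonium ion and displaced by the acidic 7-hydroxyl of the coumarin, the two tertiary alcohols being inert.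

**Compound list**
1 | (R)-(−)-linalool, (3R)-3,7-dimethylocta-1,6-dien-3-ol | CC(C)=CCC[C@@](C)(O)C=C | starting material
2 | (3S)-1-(9-borabicyclo[3.3.1]nonan-9-yl)-3,7-dimethyloct-6-en-3-ol (same spatial arrangement as 1; the descriptor changes because of the boron substituent) | CC(C)=CCC[C@@](C)(O)CCB1C2CCCC1CCC2 | intermediate
3 | (3R)-3,7-dimethyloct-6-ene-1,3-diol | CC(C)=CCC[C@@](C)(O)CCO | intermediate
4 | (4R)-2,2,4-trimethyl-4-(4-methylpent-3-en-1-yl)-1,3-dioxane | CC(C)=CCC[C@]1(C)CCOC(C)(C)O1 | intermediate
5 | 3,3-dimethyl-5-{2-[(4R)-2,2,4-trimethyl-1,3-dioxan-4-yl]ethyl}-1,2,4-trioxolane (both epimers at the trioxolane CH) | CC1(C)OOC(CC[C@]2(C)CCOC(C)(C)O2)O1 | intermediate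
6 | 3-[(4R)-2,2,4-trimethyl-1,3-dioxan-4-yl]propanal | O=CCC[C@]1(C)CCOC(C)(C)O1 | intermediate
7 | ethyl 2-[bis(2,2,2-trifluoroethoxy)phosphoryl]propanoate | CCOC(=O)C(C)P(=O)(OCC(F)(F)F)OCC(F)(F)F | starting material
8 | potassium salt of the α-carbanion of 7 | [K+].CCOC(=O)[C-](C)P(=O)(OCC(F)(F)F)OCC(F)(F)F | intermediate
9 | ethyl (2Z)-2-methyl-5-[(4R)-2,2,4-trimethyl-1,3-dioxan-4-yl]pent-2-enoate | CCOC(=O)/C(C)=C\CC[C@]1(C)CCOC(C)(C)O1 | intermediate
10 | (2Z)-2-methyl-5-[(4R)-2,2,4-trimethyl-1,3-dioxan-4-yl]pent-2-en-1-ol | OC/C(C)=C\CC[C@]1(C)CCOC(C)(C)O1 | intermediate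
11 | (4R)-4-[(3Z)-5-bromo-4-methylpent-3-en-1-yl]-2,2,4-trimethyl-1,3-dioxane | BrC/C(C)=C\CC[C@]1(C)CCOC(C)(C)O1 | intermediate
12 | N-methoxy-N-methylacetamide | CON(C)C(C)=O | starting material
13 | lithium 1-[methoxy(methyl)amino]ethen-1-olate | [Li+].[O-]C(=C)N(C)OC | intermediate
14 | (4Z)-N-methoxy-N,4-dimethyl-7-[(4R)-2,2,4-trimethyl-1,3-dioxan-4-yl]hept-4-enamide | CON(C)C(=O)CC/C(C)=C\CC[C@]1(C)CCOC(C)(C)O1 | intermediate
15 | N-methoxy-N-methyl-3-[(2S,3R)-2-methyl-3-{2-[(4R)-2,2,4-trimethyl-1,3-dioxan-4-yl]ethyl}oxiran-2-yl]propanamide | CON(C)C(=O)CC[C@]1(C)O[C@@H]1CC[C@]2(C)CCOC(C)(C)O2 | intermediate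
16 | isopropenylmagnesium bromide (prop-1-en-2-ylmagnesium bromide) | C=C(C)[Mg]Br | starting material
17 | bromomagnesium alkoxide of the tetrahedral adduct of 16 to the amide carbonyl of 15 (N,O-chelate; new carbinol carbon unassigned) | CON(C)C(O[Mg]Br)(CC[C@]1(C)O[C@@H]1CC[C@]2(C)CCOC(C)(C)O2)C(C)=C | intermediate
18 | 2-methyl-5-[(2S,3R)-2-methyl-3-{2-[(4R)-2,2,4-trimethyl-1,3-dioxan-4-yl]ethyl}oxiran-2-yl]pent-1-en-3-one | C=C(C)C(=O)CC[C@]1(C)O[C@@H]1CC[C@]2(C)CCOC(C)(C)O2 | intermediate
19 | lithium 2-methyl-5-[(2S,3R)-2-methyl-3-{2-[(4R)-2,2,4-trimethyl-1,3-dioxan-4-yl]ethyl}oxiran-2-yl]pent-2-en-3-olate | [Li+].[O-]C(=C(C)C)CC[C@]1(C)O[C@@H]1CC[C@]2(C)CCOC(C)(C)O2 | intermediate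
20 | (3R,4S)-4-hydroxy-2,2,4-trimethyl-3-{2-[(4R)-2,2,4-trimethyl-1,3-dioxan-4-yl]ethyl}cyclohexan-1-one | CC1(C)C(=O)CC[C@](C)(O)[C@@H]1CC[C@]2(C)CCOC(C)(C)O2 | intermediate
21 | (3R,4S)-3-[(3R)-3,5-dihydroxy-3-methylpentyl]-4-hydroxy-2,2,4-trimethylcyclohexan-1-one | CC1(C)C(=O)CC[C@](C)(O)[C@@H]1CC[C@@](C)(O)CCO | intermediate
22 | umbelliferone (7-hydroxy-2H-chromen-2-one) | Oc1ccc2ccc(=O)oc2c1 | starting material
23 | 7-({(3R)-3-hydroxy-5-[(1R,6S)-6-hydroxy-2,2,6-trimethyl-3-oxocyclohexyl]-3-methylpentyl}oxy)-2H-chromen-2-one | CC1(C)C(=O)CC[C@](C)(O)[C@@H]1CC[C@@](C)(O)CCOc1ccc2ccc(=O)oc2c1 | target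

**Totals**
Total step count: 12. Longest linear sequence: 12 steps (1 → 23); the other starting materials 7, 12, 16 and 22 are used as bought.

**Steps most likely to fail**

1. Step 10 (proposed new method). What may go wrong: hydride delivery to the carbonyl carbon instead of the olefin terminus, O-alkylation of the enolate by the epoxide, or proton transfer that scrambles the enolate before ring closure. The fallback uses known reaction types only; it sets out from bromide 11 and comes back at 20. Alkylation of methyl 4-methyl-3-oxopentanoate with 11 (K2CO3, acetone, reflux) should give the allylated β-keto ester F1. Shi epoxidation as in step 8 should give the epoxy β-keto ester F2. Two equivalents of LiN(i-Pr)2 (THF, −78 → 0 °C) should form the α,γ-dianion, whose γ-carbanion (the isopropyl carbon) is the only strongly nucleophilic site and should open the oxirane at its secondary carbon (γ-alkylation of a β-keto ester dianion) to give the cyclic β-keto ester F3. Krapcho dealkoxycarbonylation (LiCl, wet DMSO, 140 °C) then returns 20. The carbanion needs no hydride and cannot O-alkylate.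

2. Step 8. What may go wrong: poor facial discrimination by the dioxirane on the Z-olefin, which would give epoxide diastereomers that differ only at a pair remote from the existing centre, or oxidative loss of the ketone catalyst before conversion is complete. The fallback sets out from allylic alcohol 10 and comes back at 15. Sharpless asymmetric epoxidation of 10 (Ti(OiPr)4, L-(+)-diethyl tartrate, t-BuOOH, 4 Å sieves, CH2Cl2, −20 °C) should give the epoxy alcohol F4 under reagent control of well-defined facial sense. Dess–Martin oxidation (NaHCO3, CH2Cl2) should give the epoxy aldehyde F5. Horner–Wadsworth–Emmons reaction with diethyl {2-[methoxy(methyl)amino]-2-oxoethyl}phosphonate (NaH, THF) should give the unsaturated epoxy Weinreb amide F6. Diimide reduction (2-nitrobenzenesulfonyl hydrazide, Et3N, CH2Cl2) should saturate the electron-poor olefin without hydrogenolysis of the allylic epoxide and return 15. This path also avoids steps 6 and 7.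

3. Step 7. What may go wrong: self-condensation or fragmentation of the amide enolate (loss of formaldehyde from the N-methoxy group) outrunning the SN2 alkylation, or SN2′ attack on the allylic bromide. The fallback sets out from 11 and comes back at 14. Alkylation of dimethyl malonate with 11 (NaH, THF, 0 °C → rt) should give the allylated malonate F7. Krapcho dealkoxycarbonylation (NaCl, wet DMSO, 150 °C) should give the methyl ester F8. Treatment with N,O-dimethylhydroxylamine hydrochloride and i-PrMgCl (THF, −20 °C) should convert the ester into the Weinreb amide 14. A soft, stabilised carbanion replaces the fragile amide enolate.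

**Further compounds**
F1 | step 10 | methyl (4Z)-4-methyl-2-(2-methylpropanoyl)-7-[(4R)-2,2,4-trimethyl-1,3-dioxan-4-yl]hept-4-enoate (both epimers at C2) | COC(=O)C(C/C(C)=C\CC[C@]1(C)CCOC(C)(C)O1)C(=O)C(C)C
F2 | step 10 | methyl 4-methyl-2-{[(2S,3R)-2-methyl-3-{2-[(4R)-2,2,4-trimethyl-1,3-dioxan-4-yl]ethyl}oxiran-2-yl]methyl}-3-oxopentanoate (both epimers at C2) | COC(=O)C(C[C@]1(C)O[C@@H]1CC[C@]2(C)CCOC(C)(C)O2)C(=O)C(C)C
F3 | step 10 | methyl (4R,5S)-5-hydroxy-3,3,5-trimethyl-2-oxo-4-{2-[(4R)-2,2,4-trimethyl-1,3-dioxan-4-yl]ethyl}cyclohexane-1-carboxylate (both epimers at C1) | CC1(C)C(=O)C(C(=O)OC)C[C@](C)(O)[C@@H]1CC[C@]2(C)CCOC(C)(C)O2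
F4 | step 8 | [(2S,3R)-2-methyl-3-{2-[(4R)-2,2,4-trimethyl-1,3-dioxan-4-yl]ethyl}oxiran-2-yl]methanol | OC[C@]1(C)O[C@@H]1CC[C@]2(C)CCOC(C)(C)O2
F5 | step 8 | (2R,3R)-2-methyl-3-{2-[(4R)-2,2,4-trimethyl-1,3-dioxan-4-yl]ethyl}oxirane-2-carbaldehyde | O=C[C@]1(C)O[C@@H]1CC[C@]2(C)CCOC(C)(C)O2
F6 | step 8 | (2E)-N-methoxy-N-methyl-3-[(2S,3R)-2-methyl-3-{2-[(4R)-2,2,4-trimethyl-1,3-dioxan-4-yl]ethyl}oxiran-2-yl]prop-2-enamide | CON(C)C(=O)/C=C/[C@]1(C)O[C@@H]1CC[C@]2(C)CCOC(C)(C)O2
F7 | step 7 | dimethyl 2-{(2Z)-2-methyl-5-[(4R)-2,2,4-trimethyl-1,3-dioxan-4-yl]pent-2-en-1-yl}propanedioate | COC(=O)C(C/C(C)=C\CC[C@]1(C)CCOC(C)(C)O1)C(=O)OC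
F8 | step 7 | methyl (4Z)-4-methyl-7-[(4R)-2,2,4-trimethyl-1,3-dioxan-4-yl]hept-4-enoate | COC(=O)CC/C(C)=C\CC[C@]1(C)CCOC(C)(C)O1
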